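# Total synthesis proposal for CNP0231466.1 by masked o-benzoquinone cycloaddition and oxa-di-π-methane rearrangement

Abbreviations: TBDPS = tert-butyldiphenylsilyl, TIPS = triisopropylsilyl, PMB = 4-methoxybenzyl, TES = triethylsilyl. Atom numbers (C8, O33 and so on) are the positions of the atoms in the SMILES string of the target and are kept for every intermediate.

## Analysis of the target

The skeleton is tetracyclic. Ring A (C8-C9-C11-C14-C36) and ring C (C8-C25-C27-C34-C36) form a cis-fused diquinane that shares the C8–C36 bond. Ring B (C8-C25-C23-C15-C14-C36) ties C25 of ring C to C14 of ring A through the enolised β-diketone carbons C23 and C15, and the γ-lactone ring D (C27-C29-C31-O33-C34) sits on the C27–C34 edge. There are eight stereocentres, five of them fully substituted (C8, C11, C25, C27, C34), and C8, C25, C27 and C34 are contiguous on one cyclopentane. C8, C14, C25 and C36 are locked to each other by the ring system, so the independent elements are the handedness of the core, C11, the face of ring C that carries the lactone, and C29.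

All five carbons of ring C carry their ring-forming bonds (to C9, C23, C29, O33 and C14) on one face and the small groups (C6 acyl, C26, O28–H, C35, H) on the other. O13 lies on the open face of ring A, and the C30 methyl lies on the concave face of the lactone, cis to C25 and trans to O28. Sensitive groups are:

- the two sorbyl dienones;
- the non-enolisable 1,3-diketone C6/C9 (retro-Claisen);
- the tertiary α-ketol C9/C11;
- the tertiary hydroxyl on C27, which is aldol-related to both C23 and C31 (retro-aldol);
- the epimerisable C29.

The difficulty is the density: four adjacent quaternary carbons, and an oxygen in a different oxidation state on almost every ring carbon. The strategy rests on two observations. First, C9, C11 and C34 all bear oxygen, and if the C11–C14 bond is moved back to C34 they stand in a row like the three oxygens of a pyrogallol-type arene. Second, rings A and C are exactly the cis-diquinane that a bicyclo[2.2.2]oct-5-en-2-one gives on a 1,2-acyl shift.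

## Retrosynthetic reasoning

**C5–C6 (39 to 35 and 37).** The sorbyl ketone on C8 is a Michael acceptor, a chromophore and part of a cleavable 1,3-diketone, so it is made last. Cutting C5–C6 leads to aldehyde 35 and dienyl iodide 37. The forward reaction must add a dienyl metal to an aldehyde in the presence of ketones, a lactone, an enol and free tertiary alcohols, and the resulting carbinol 38 must be oxidised without base.

**C14–C15 and the C11 oxygen (33 to 32).** Ring B is opened at C14–C15 because C15 is the central carbon of a β-diketone, a soft carbon nucleophile, and C14 is β to the C9 ketone. Conjugate addition would leave C11 to be hydroxylated later beside a far more oxidisable β-diketone enolate. The oxygen is therefore put on first as a C11–C14 epoxide on the open face of ring A (28). Opening this epoxide at C14 from the concave face, the only face the tether can reach, forms ring B, inverts C14 and leaves O13 on C11 in one step.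

**C15–C23 (32 to 28 and 30) and release of C9 and C23 (26 from 25).** The diketone comes from an aldol between aldehyde C23 and the methyl ketone 30, followed by oxidation. This brings in C15 to C22 in one piece and needs only an aldehyde on the quaternary C25. The C9 ketone and the C23 alcohol are released together from one cyclic mixed ketal in 25, so C23 never has to be told apart from other hydroxyl groups.

**Lactone ring D (25 back to 18).** The C27–C29 bond must be formed on the concave face of ring C, where no external reagent would go, so C29 is delivered from O33 as an ester enolate onto the C27 ketone (22 to 23). O33 and C35 are set one step earlier by adding a methyl nucleophile to the C34 ketone of 18 from the convex face, and the hindered alkoxide is acylated in the same flask (20). C29 is adjusted afterwards by protonation (24). The C27 hydroxyl is then capped (25) so that it cannot fragment by retro-aldol once C23 is a carbonyl group.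

**C14–C34 (18 to 16 to 15).** Diquinane 18 is the product of cleaving the one extra bond of the cyclopropyl ketone 15. Adding the C12 methyl to the C11 ketone first (16) means that the ionisation which opens C14–C34 also creates the C11=C14 alkene, the later enone of ring A. It also means that C11 and C34 are never ketones at the same time, so each methyl addition meets a single carbonyl group.

**C11–C14 and C34–C36 (15 to 14), the key disconnection.** The tricyclic ketone 15 is the 1,2-acyl-shift isomer of the bicyclo[2.2.2]octenone 14. The forward reaction must move C11 from C34 to C14, join C34 to C36, and avoid the 1,3-shift.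

**C8–C25 and C27–C34 (14 to 13 to 7 and 11).** The bicyclooctenone is the Diels–Alder adduct of a cyclohexadienone made by oxidising phenol 7 in the presence of alkenol 11. Making the dienophile part of the ketal has three consequences:

- the two-atom tether O–C23 forces C25 onto C8 and C27 onto C34, and places C23 on the side of the ketal bridge, which is the configuration ring B needs;
- the Z enol ether places O28 on the concave side, which later keeps the convex face of C34 free;
- the cycloaddition that joins two fully substituted carbons is intramolecular.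

The adduct is racemic and is resolved at once (13 to 14).

**Arene and alkenol (7 from 1; 11 from 8).** The oxidation must put the second ketal oxygen on C9 and not on C34. Phenol 7 therefore carries a methoxy group only on C9 and a silyloxy group on C34, a pattern available from 1 by standard selective protection. Alkenol 11 needs its Z geometry, which is secured by passing through the six-membered enol acetal 10.

## Alternatives that were turned down

**Alternative 1:** Cut C8–C9, C8–C25, C36–C14 and C36–C34 and make rings A and C in one flask by the Weiss–Cook condensation of 3-(benzyloxy)-2-oxopropanal A1 with two molecules of dimethyl 3-oxopentanedioate A2, giving the bis-enol tetraester A3.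

- For it: four C–C bonds, both rings and the cis fusion come from commodity chemicals in one step, and the ester carbons on C14 and C25 are already C15 and C23. On step count to the bare diquinane it is clearly stronger than the chosen route.
- Against it: A3 has two nearly equivalent rings, whereas the target decorates them quite differently. The condensation puts ketone oxygen on C11 and C27 and carbon on C9 and C34. The C9 ester would have to be excised and C9 oxidised, C11 turned into a methyl carbinol, four esters and two enols told apart, and C25, C27 and C34 made quaternary one by one with no element that controls facial selectivity. The material is also racemic.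
- Comparison: the chosen strategy is longer to the core but delivers every oxygen to the right carbon from the arene, sets C25 through the tether, and differentiates the two rings from the start.

**Alternative 2:** Cut C9–C11 and close ring A last by a carbene-catalysed aldehyde–ketone benzoin reaction of the seco aldehyde A4, using the carbene from 3-benzyl-5-(2-hydroxyethyl)-4-methylthiazolium chloride A5, to give the O28 silyl ether A6 of the target.

- For it: the step forms the tertiary α-ketol directly, and only a desilylation follows. In endgame convergence it is stronger than the chosen route.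
- Against it: A4 already contains rings B, C and D, seven of the eight stereocentres and both sorbyl groups, so the real problem is only postponed. In A4 the aldehyde sits on quaternary C8 next to the sorbyl ketone (prone to deformylation), the acyl-anion equivalent has two dienones within reach (Stetter addition), the β-diketone is acidic enough to quench the carbene, and the C11 configuration depends on an uncontrolled facial choice at the acetyl group.
- Comparison: the chosen route builds rings A and C early in a rigid bicycle and sets C11 by a face-selective epoxidation.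

**Alternative 3:** Cut C8–C25 and join the two β-diketone carbons of the hydroazulene tetraketone A7 by oxidising its dilithium bis-enolate with [Fe(DMF)3Cl2][FeCl4] A8 (trivalent iron), giving the tricyclic tetraketone A9 with rings B and C closed at once.

- For it: the most congested bond of the molecule, between two quaternary carbons, is made directly and late from a simpler 5–7 bicycle. If the step worked the route would be shorter than the chosen one.
- Against it: two stabilised, hindered enolate carbons would have to couple across a seven-membered ring. O–C coupling, over-oxidation and radical addition to the dienone are all open, there is no close analogy for such a transannular coupling to vicinal quaternary centres, and A7 with its own three stereocentres is not a trivial target. The lactone would still be missing in A9.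
- Comparison: the chosen route makes C8–C25 in a tethered cycloaddition and keeps its main risk in a photochemical step with direct precedent.

Key step: step 12

## Remarks on the chemistry

- The cycloadduct is formed as the racemate and resolved in step 11. The racemic compounds 12 and 13 are written in the list as 1:1 pairs of enantiomers.
- Compound 32 is listed as the diketo tautomer. Compounds 33 to 39 are listed as the C16 enol hydrogen-bonded to the C23 carbonyl.

## Route

Step 1
Reactants: 1 2,3,4-trihydroxybenzaldehyde
Product: 2 4-hydroxy-2,2-diphenyl-1,3-benzodioxole-5-carbaldehyde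
Conditions: Ph2CCl2, Ph2O, 170 °C
Reagents that add atoms: dichlorodiphenylmethane, ClC(Cl)(c1ccccc1)c1ccccc1
Why: Ketalisation of the catechol pair O3/O4 (the later oxygens on C11 and C34); the 2-hydroxyl is held in a hydrogen bond to the aldehyde and is the least nucleophilic, so it stays free.

Step 2
Reactants: 2 4-hydroxy-2,2-diphenyl-1,3-benzodioxole-5-carbaldehyde
Product: 3 4-methoxy-2,2-diphenyl-1,3-benzodioxole-5-carbaldehyde
Conditions: MeI, K2CO3, DMF, 40 °C
Reagents that add atoms: iodomethane, CI
Why: Williamson methylation of the only free phenol; this methoxy group marks the carbon that becomes C9.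

Step 3
Reactants: 3 4-methoxy-2,2-diphenyl-1,3-benzodioxole-5-carbaldehyde
Product: 4 3,4-dihydroxy-2-methoxybenzaldehyde
Conditions: AcOH/H2O (4:1), 100 °C
Reagents that add atoms: none
Why: Acid hydrolysis of the diaryl ketal; the aryl methyl ether and the aldehyde are stable to aqueous acetic acid.

Step 4
Reactants: 4 3,4-dihydroxy-2-methoxybenzaldehyde
Product: 5 3-hydroxy-2-methoxy-4-[(triisopropylsilyl)oxy]benzaldehyde
Conditions: TIPSCl (1.05 equiv), imidazole, DMF, 0 °C
Reagents that add atoms: chlorotriisopropylsilane, CC(C)[Si](Cl)(C(C)C)C(C)C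
Why: Selective silylation of the 4-hydroxyl, which is the more acidic one (para to the aldehyde) and the less hindered one (the 3-hydroxyl is flanked on both sides); the bulky silyl group is slow to migrate.

Step 5
Reactants: 5 3-hydroxy-2-methoxy-4-[(triisopropylsilyl)oxy]benzaldehyde
Product: 6 3-(hydroxymethyl)-2-methoxy-6-[(triisopropylsilyl)oxy]phenol
Conditions: NaBH4, MeOH/THF, 0 °C
Reagents that add atoms: none
Why: Borohydride reduction of the aldehyde to the benzylic alcohol (C6) at low temperature and short contact time.

Step 6
Reactants: 6 3-(hydroxymethyl)-2-methoxy-6-[(triisopropylsilyl)oxy]phenol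
Product: 7 3-{[(tert-butyldiphenylsilyl)oxy]methyl}-2-methoxy-6-[(triisopropylsilyl)oxy]phenol
Conditions: TBDPSCl (1.05 equiv), imidazole, CH2Cl2, 0 °C
Reagents that add atoms: tert-butyl(chloro)diphenylsilane, CC(C)(C)[Si](Cl)(c1ccccc1)c1ccccc1
Why: Silylation of the primary alcohol is much faster than that of the phenol, which is flanked by the methoxy and silyloxy groups; TBDPS is chosen to outlast the later acid steps.

Step 7
Reactants: 8 2-methylidenepropane-1,3-diol
Product: 9 2-(4-methoxyphenyl)-5-methylidene-1,3-dioxane
Conditions: 4-MeOC6H4CH(OMe)2, PPTS (cat.), CH2Cl2, 20 °C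
Reagents that add atoms: 4-methoxybenzaldehyde dimethyl acetal, COC(OC)c1ccc(OC)cc1
Why: Acid-catalysed transacetalisation of the 1,3-diol to the six-membered arylidene acetal.

Step 8
Reactants: 9 2-(4-methoxyphenyl)-5-methylidene-1,3-dioxane
Product: 10 (±)-2-(4-methoxyphenyl)-5-methyl-4H-1,3-dioxine
Conditions: RuHCl(CO)(PPh3)3 (2 mol %), toluene, 110 °C
Reagents that add atoms: none
Why: Metal-hydride isomerisation of the exocyclic alkene into the ring, driven by conjugation with oxygen (known for 5-methylidene-1,3-dioxanes); the two CH2O arms are equivalent, and the ring locks the enol ether with O and CH2O cis.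

Step 9
Reactants: 10 (±)-2-(4-methoxyphenyl)-5-methyl-4H-1,3-dioxine
Product: 11 (Z)-3-[(4-methoxybenzyl)oxy]-2-methylprop-2-en-1-ol
Conditions: iBu2AlH, CH2Cl2, –78 to –20 °C; aqueous potassium sodium tartrate
Reagents that add atoms: none
Why: Reductive opening of the arylidene acetal: aluminium binds the more basic alkyl oxygen, that C–O bond breaks and hydride goes to the oxocarbenium ion on the enol oxygen, so the PMB group ends on the enol oxygen and the allylic alcohol is freed with the Z geometry of the ring retained.

Step 10
Reactants: 7 3-{[(tert-butyldiphenylsilyl)oxy]methyl}-2-methoxy-6-[(triisopropylsilyl)oxy]phenol; 11 (Z)-3-[(4-methoxybenzyl)oxy]-2-methylprop-2-en-1-ol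
Product: 13 racemic tethered Diels–Alder adduct (the structure of 14 as a 1:1 pair of enantiomers), via dienone ketal 12 (not isolated)
Conditions: PhI(OAc)2 (1.1 equiv), 11 (3 equiv), NaHCO3, CH2Cl2, 0 °C; then toluene, 80 °C
Reagents that add atoms: none
Why: The oxidant turns the phenol into an electrophilic dienone precursor that the alkenol attacks at C9, the only ortho carbon bearing a methoxy group (C34 carries the bulky silyloxy group, which does not form a ketal), giving 12. The tethered enol ether then adds across C8 and C34 in an intramolecular inverse-demand Diels–Alder reaction (tandem oxidative acetalisation and cycloaddition of 2-methoxyphenols with alkenols). The two-atom tether forces C25 onto C8, C27 onto C34 and C23 onto the ketal side, and the Z alkene puts O28 on the side of the C9–C11 bridge.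

Step 11
Reactants: 13 racemic tethered Diels–Alder adduct
Product: 14 single enantiomer of the adduct: bicyclo[2.2.2]oct-5-en-2-one with ketone C11; bridgeheads C8 (CH2OTBDPS) and C34 (OTIPS); alkene C14=C36; C9 methyl ketal whose second oxygen is tied through C23H2 to C25 in a tetrahydrofuran ring; C26 methyl on the alkene side; O28–PMB on the side of the C9–C11 bridge
Conditions: preparative supercritical-fluid chromatography, amylose tris(3,5-dimethylphenylcarbamate) phase, CO2/iPrOH
Reagents that add atoms: none
Why: No bond is made; the enantiomers are separated at the first chiral intermediate so that all later material has the C8 configuration of the target, which would be confirmed by anomalous-dispersion X-ray analysis of a silicon-containing crystal or by correlation at the end.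

Step 12
Reactants: 14 single enantiomer of the bicyclo[2.2.2]oct-5-en-2-one
Product: 15 tricyclo[3.3.0.0]octan-3-one: rings A and C closed, extra cyclopropane C14-C34-C36, ketone C11 now on C14, OTIPS on C34, all other groups as in 14
Conditions: hν (300 nm lamps, Pyrex), acetone (solvent and sensitiser), argon, 20 °C
Reagents that add atoms: none
Why: Triplet acetone transfers its energy to the β,γ-enone; the carbonyl carbon C11 bonds to the alkene carbon C14, the C11–C34 bond then breaks to leave the 1,3-diradical C34/C36, and after spin inversion C34–C36 closes. This is the oxa-di-π-methane rearrangement of bicyclo[2.2.2]oct-5-en-2-ones from masked o-benzoquinones, known also with an oxygenated bridgehead and with the fused tetrahydrofuran of tethered adducts. Ring A (C8-C9-C11-C14-C36) is closed by the 1,2-acyl migration, a three-membered bridging of C11 onto C14 followed by opening of the oxycyclopropane; ring C (C8-C25-C27-C34-C36) is closed by recombination of the 1,3-diradical, which also forms the cyclopropane. The new stereocentres C14 and C36 are fixed by the rigid bicycle: C11 can only reach the face of C14 it already overhangs and C34 can only bond to C36 across one face, so the diquinane is cis-fused and C8, C9, C25 and C27 pass through unchanged. The step needs the 1,2- and not the 1,3-acyl shift, which sensitisation instead of direct excitation secures; it also needs a single ketone chromophore, which the substrate has because C6 and C27 are ethers and C23 is the ether carbon of the ketal, while the aryl groups do not absorb behind Pyrex. The silyloxy donor on C34 and the carbonyl on C14 leave the cyclopropane set up for cleavage of the C14–C34 bond only.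

Step 13
Reactants: 15 tricyclo[3.3.0.0]octan-3-one
Product: 16 tertiary cyclopropyl carbinol: C11 bears C12 methyl and OH
Conditions: MeLi, THF, –78 °C
Reagents that add atoms: methyllithium, C[Li]
Why: 1,2-Addition to the only carbonyl group, a non-enolisable cyclopropyl ketone; the configuration of the carbinol (drawn for attack anti to C34) does not matter because C11 becomes sp2 in step 14.

Step 14
Reactants: 16 tertiary cyclopropyl carbinol
Product: 18 diquinane β,γ-unsaturated ketone: C34 ketone, C11(CH3)=C14 alkene, C9 ketal and O28–PMB unchanged, via mesylate 17 (not isolated)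
Conditions: MsCl, Et3N, CH2Cl2, –40 to 0 °C; then aqueous NaHCO3
Reagents that add atoms: none
Why: Sulfonylation makes the hydroxyl on the cyclopropylcarbinyl carbon a leaving group; ionisation is pushed by the silyloxy group on C34, so the C14–C34 bond opens to the C11=C14 alkene and a silyloxocarbenium ion that gives up its silyl group to chloride (ring opening of a 2-silyloxycyclopropyl carbinol to a β,γ-unsaturated ketone). The medium stays basic, so the ketal and the alkene position are kept.

Step 15
Reactants: 18 diquinane β,γ-unsaturated ketone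
Product: 20 2-bromopropanoate of the C34 tertiary alcohol: C35 methyl on the convex face, O33 on the concave face, epimers at the CHBr carbon, via cerium alkoxide 19 (not isolated)
Conditions: MeLi, CeCl3, THF, –78 °C; then 2-bromopropanoyl bromide, –78 to –20 °C
Reagents that add atoms: methyllithium, C[Li]; 2-bromopropanoyl bromide, CC(Br)C(=O)Br
Why: The organocerium reagent adds to the enolisable ketone without deprotonating C36 and comes from the convex face of the diquinane, which is also the face away from the C27 ether oxygen and from ring A; this sets C34. The hindered tertiary alkoxide is acylated in the same flask, where it is most reactive.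

Step 16
Reactants: 20 2-bromopropanoate with O28–PMB
Product: 21 C27 secondary alcohol
Conditions: DDQ, CH2Cl2/pH 7 buffer, 0 °C
Reagents that add atoms: none
Why: Oxidative cleavage of the PMB ether; the silyl ether, the ketal, the bromo ester and the trisubstituted alkene are inert, and the short neutral treatment limits acyl migration from O33 to O28.

Step 17
Reactants: 21 C27 secondary alcohol
Product: 22 C27 ketone
Conditions: Dess–Martin periodinane, NaHCO3, CH2Cl2, 20 °C
Reagents that add atoms: none
Why: Oxidation of a hindered secondary alcohol to a ketone that has no α-hydrogen, because C25 and C34 are fully substituted.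

Step 18
Reactants: 22 C27 ketone with the 2-bromopropanoate on O33
Product: 23 β-hydroxy-γ-lactone: ring D closed, O28–H on the convex face, C30 methyl cis to O28 (the C29 epimer of the target)
Conditions: SmI2 (2.2 equiv), THF, –78 °C
Reagents that add atoms: none
Why: SmI2 (divalent samarium) reduces the C–Br bond faster than anything else and the samarium enolate adds to the neighbouring ketone (intramolecular Reformatsky reaction); because C29 is delivered from O33 it can only arrive on the concave face, which sets C27. In the cyclic transition state the enolate substituent that points under ring C should be hydrogen, so C30 is expected cis to O28, and this is corrected in step 19.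

Step 19
Reactants: 23 β-hydroxy-γ-lactone, C29 epimer
Product: 24 β-hydroxy-γ-lactone with the C29 configuration of the target (C30 on the concave face, trans to O28)
Conditions: LiN(iPr)2 (2.5 equiv), THF, –78 °C; then AcOH, –78 °C
Reagents that add atoms: none
Why: Double deprotonation gives the alkoxide–enolate dianion, which does not undergo retro-aldol cleavage at –78 °C (as in Fráter–Seebach chemistry); kinetic protonation of the planar enolate from the convex face of the bicycle made of the lactone and ring C places hydrogen cis to O28 and the methyl group on the concave face.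

Step 20
Reactants: 24 β-hydroxy-γ-lactone
Product: 25 C27 triethylsilyl ether
Conditions: Et3SiOTf, 2,6-lutidine, CH2Cl2, –78 to 0 °C
Reagents that add atoms: triethylsilyl trifluoromethanesulfonate, CC[Si](CC)(CC)OS(=O)(=O)C(F)(F)F
Why: Silylation of the tertiary hydroxyl with the silyl triflate; the aldol-type oxygen on C27 is thereby never an alkoxide while C23 is a carbonyl group, which closes the retro-aldol pathway in steps 23 to 27.

Step 21
Reactants: 25 C27 triethylsilyl ether with the C9 mixed ketal
Product: 26 ring A enone (C9 ketone, C11=C14) with the C23 primary alcohol on C25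
Conditions: PPTS (0.2 equiv), acetone/H2O (10:1), 40 °C
Reagents that add atoms: water, O
Why: Mild hydrolysis of the allylic mixed ketal through the conjugated cyclic oxocarbenium ion releases the C9 carbonyl and the C23 alcohol together; the weak acid spares the silyl ethers, and the alcohol is oxidised at once in step 22 so that it cannot add to the enone.

Step 22
Reactants: 26 ring A enone with the C23 primary alcohol
Product: 27 C23 aldehyde
Conditions: Dess–Martin periodinane, NaHCO3, CH2Cl2, 20 °C
Reagents that add atoms: none
Why: Neutral oxidation of the primary alcohol; the aldehyde sits on quaternary C25 and cannot enolise or epimerise.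

Step 23
Reactants: 27 C23 aldehyde with the ring A enone
Product: 28 C11,C14-epoxy ketone with the epoxide oxygen O13 on the open face of ring A
Conditions: tBuOOH, DBU, CH2Cl2, 0 to 20 °C
Reagents that add atoms: tert-butyl hydroperoxide, CC(C)(C)OO
Why: Weitz–Scheffer epoxidation: the hydroperoxide anion adds to C14 from the convex face of ring A (the concave face is covered by C23 and C34) and the enolate closes the epoxide, which puts O13 on C11 with the configuration of the target. The aldehyde has no α-hydrogen and the C27 oxygen is protected.

Step 24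
Reactants: 29 sorbic acid, (2E,4E)-hexa-2,4-dienoic acid
Product: 30 (3E,5E)-hepta-3,5-dien-2-one
Conditions: MeLi (2.2 equiv), Et2O, 0 °C; aqueous NH4Cl
Reagents that add atoms: methyllithium, C[Li]
Why: Addition of MeLi to the lithium carboxylate stops at the dilithium gem-diolate, which gives the methyl ketone on work-up; this reagent carries C15 to C22.

Step 25
Reactants: 28 C11,C14-epoxy ketone with the C23 aldehyde; 30 (3E,5E)-hepta-3,5-dien-2-one
Product: 31 aldol adduct: C23 carbinol (both epimers) joined through C15H2 to the C16 dienyl ketone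
Conditions: 30, LiN(iPr)2, THF, –78 °C; then 28, –78 °C; AcOH
Reagents that add atoms: none
Why: Kinetic deprotonation of 30 on the methyl side and aldol addition to the aldehyde, which at –78 °C is far more electrophilic than the hindered epoxy ketone or the lactone; forms C15–C23.

Step 26
Reactants: 31 aldol adduct
Product: 32 β-diketone C23(=O)–C15H2–C16(=O)–dienyl on C25, epoxy ketone unchanged
Conditions: Dess–Martin periodinane, NaHCO3, CH2Cl2, 20 °C
Reagents that add atoms: none
Why: Oxidation of the β-hydroxy ketone to the 1,3-diketone under neutral conditions, which removes the C23 stereocentre.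

Step 27
Reactants: 32 β-diketone with the C11,C14-epoxy ketone
Product: 33 tetracycle with ring B closed: C14–C15 bond, C11 tertiary alcohol, enolised C16/C23 diketone, O28–TES, C6–OTBDPS
Conditions: Cs2CO3, MeCN, 20 to 40 °C; then aqueous NaH2PO4
Reagents that add atoms: none
Why: The caesium diketonate attacks C14 from the concave face, the only face its tether reaches and exactly anti to the epoxide C–O bond (6-exo-tet opening of an epoxide by a 1,3-dicarbonyl carbanion); ring B closes, C14 is inverted to the target configuration and O13 stays on C11. C11 is fully substituted, so substitution next to the carbonyl is impossible, and the new alkoxide is protonated by the more acidic diketone.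

Step 28
Reactants: 33 tetracycle with O28–TES and C6–OTBDPS
Product: 34 triol: C6 primary alcohol, C11 and C27 tertiary alcohols
Conditions: HF·pyridine, pyridine, THF, 0 to 20 °C
Reagents that add atoms: none
Why: Fluoride removes both silyl ethers in a buffered, weakly acidic medium that spares the α-ketol, the aldol-type hydroxyl and the dienyl diketone.

Step 29
Reactants: 34 triol
Product: 35 C6 aldehyde
Conditions: nPr4N[RuO4] (5 mol %), N-methylmorpholine N-oxide, 4 Å molecular sieves, CH2Cl2, 20 °C
Reagents that add atoms: none
Why: Ley–Griffith oxidation of the only primary alcohol; the tertiary alcohols cannot be oxidised. The aldehyde may rest as a lactol with O13 but reacts from the open form.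

Step 30
Reactants: 36 (E)-but-2-enal
Product: 37 (1E,3E)-1-iodopenta-1,3-diene
Conditions: CHI3, CrCl2, THF, 0 °C
Reagents that add atoms: iodoform, IC(I)I
Why: Takai olefination: the geminal dichromium species made from iodoform and CrCl2 (divalent chromium) converts the aldehyde into the E vinyl iodide.

Step 31
Reactants: 35 C6 aldehyde; 37 (1E,3E)-1-iodopenta-1,3-diene
Product: 38 C6 dienyl carbinol (both C6 epimers)
Conditions: CrCl2 (6 equiv), NiCl2 (2 mol %), DMSO, 20 °C
Reagents that add atoms: none
Why: Nozaki–Hiyama–Kishi coupling: the dienylchromium reagent (trivalent chromium), formed with nickel catalysis and retention of alkene geometry, adds only to the aldehyde; ketones, the lactone, the enol and free hydroxyls are tolerated. Forms C5–C6.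

Step 32
Reactants: 38 C6 dienyl carbinol
Product: 39 CNP0231466.1
Conditions: MnO2, CH2Cl2, 20 °C
Reagents that add atoms: none
Why: MnO2 oxidises the dienylic alcohol to the dienone and leaves tertiary alcohols and the enolised diketone alone; no acid or base touches the finished molecule, and both C6 epimers converge.

## Compound list

1 | 2,3,4-trihydroxybenzaldehyde | O=Cc1ccc(O)c(O)c1O | starting material
2 | 4-hydroxy-2,2-diphenyl-1,3-benzodioxole-5-carbaldehyde | O=Cc1ccc2OC(c3ccccc3)(c3ccccc3)Oc2c1O | intermediate
3 | 4-methoxy-2,2-diphenyl-1,3-benzodioxole-5-carbaldehyde | O=Cc1ccc2OC(c3ccccc3)(c3ccccc3)Oc2c1OC | intermediate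
4 | 3,4-dihydroxy-2-methoxybenzaldehyde | O=Cc1ccc(O)c(O)c1OC | intermediate
5 | 3-hydroxy-2-methoxy-4-[(triisopropylsilyl)oxy]benzaldehyde | O=Cc1ccc(O[Si](C(C)C)(C(C)C)C(C)C)c(O)c1OC | intermediate
6 | 3-(hydroxymethyl)-2-methoxy-6-[(triisopropylsilyl)oxy]phenol | OCc1ccc(O[Si](C(C)C)(C(C)C)C(C)C)c(O)c1OC | intermediate
7 | 3-{[(tert-butyldiphenylsilyl)oxy]methyl}-2-methoxy-6-[(triisopropylsilyl)oxy]phenol | CC(C)(C)[Si](c1ccccc1)(c1ccccc1)OCc1ccc(O[Si](C(C)C)(C(C)C)C(C)C)c(O)c1OC | intermediate
8 | 2-methylidenepropane-1,3-diol | C=C(CO)CO | starting material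
9 | 2-(4-methoxyphenyl)-5-methylidene-1,3-dioxane | C=C1COC(c2ccc(OC)cc2)OC1 | intermediate
10 | (±)-2-(4-methoxyphenyl)-5-methyl-4H-1,3-dioxine (racemic acetal carbon, lost in step 9) | CC1=COC(c2ccc(OC)cc2)OC1 | intermediate
11 | (Z)-3-[(4-methoxybenzyl)oxy]-2-methylprop-2-en-1-ol | OC/C(C)=C\OCc1ccc(OC)cc1 | intermediate
12 | racemic dienone ketal: 5-{[(tert-butyldiphenylsilyl)oxy]methyl}-6-methoxy-6-{[(Z)-3-[(4-methoxybenzyl)oxy]-2-methylprop-2-en-1-yl]oxy}-2-[(triisopropylsilyl)oxy]cyclohexa-2,4-dien-1-one | O=C1C(O[Si](C(C)C)(C(C)C)C(C)C)=CC=C(CO[Si](c2ccccc2)(c2ccccc2)C(C)(C)C)[C@]1(OC)OC/C(C)=C\OCc1ccc(OC)cc1.O=C1C(O[Si](C(C)C)(C(C)C)C(C)C)=CC=C(CO[Si](c2ccccc2)(c2ccccc2)C(C)(C)C)[C@@]1(OC)OC/C(C)=C\OCc1ccc(OC)cc1 | intermediate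
13 | racemic tethered Diels–Alder adduct (14 and its mirror image, 1:1) | CC(C)(C)[Si](c1ccccc1)(c1ccccc1)OC[C@@]12[C@](OC)(OC3)C(=O)[C@@](O[Si](C(C)C)(C(C)C)C(C)C)(C=C1)[C@H](OCc1ccc(OC)cc1)[C@@]23C.CC(C)(C)[Si](c1ccccc1)(c1ccccc1)OC[C@]12[C@@](OC)(OC3)C(=O)[C@](O[Si](C(C)C)(C(C)C)C(C)C)(C=C1)[C@@H](OCc1ccc(OC)cc1)[C@]23C | intermediate
14 | bicyclo[2.2.2]oct-5-en-2-one, single enantiomer (ketone C11; C8–CH2OTBDPS; C34–OTIPS; C9 methyl ketal tied through O–C23H2 to C25; C26 syn to the alkene; O28–PMB syn to the C9–C11 bridge) | CC(C)(C)[Si](c1ccccc1)(c1ccccc1)OC[C@@]12[C@](OC)(OC3)C(=O)[C@@](O[Si](C(C)C)(C(C)C)C(C)C)(C=C1)[C@H](OCc1ccc(OC)cc1)[C@@]23C | intermediate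
15 | tricyclo[3.3.0.0]octan-3-one (rings A and C, cyclopropane C14-C34-C36, C11 ketone) | CC(C)(C)[Si](c1ccccc1)(c1ccccc1)OC[C@@]12[C@](OC)(OC4)C(=O)[C@H]3[C@@H]1[C@@]3(O[Si](C(C)C)(C(C)C)C(C)C)[C@H](OCc1ccc(OC)cc1)[C@@]24C | intermediate
16 | tertiary cyclopropyl carbinol (C11 with C12 methyl and OH) | CC(C)(C)[Si](c1ccccc1)(c1ccccc1)OC[C@@]12[C@](OC)(OC4)[C@](C)(O)[C@H]3[C@@H]1[C@@]3(O[Si](C(C)C)(C(C)C)C(C)C)[C@H](OCc1ccc(OC)cc1)[C@@]24C | intermediate
17 | C11 methanesulfonate of 16 | CC(C)(C)[Si](c1ccccc1)(c1ccccc1)OC[C@@]12[C@](OC)(OC4)[C@](C)(OS(C)(=O)=O)[C@H]3[C@@H]1[C@@]3(O[Si](C(C)C)(C(C)C)C(C)C)[C@H](OCc1ccc(OC)cc1)[C@@]24C | intermediate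
18 | diquinane β,γ-unsaturated ketone (C34 ketone, C11(CH3)=C14) | CC(C)(C)[Si](c1ccccc1)(c1ccccc1)OC[C@@]12[C@](OC)(OC4)C(C)=C[C@@H]1C(=O)[C@H](OCc1ccc(OC)cc1)[C@@]24C | intermediate
19 | dichlorocerium alkoxide of the C34 methyl carbinol | CC(C)(C)[Si](c1ccccc1)(c1ccccc1)OC[C@@]12[C@](OC)(OC4)C(C)=C[C@@H]1[C@](C)(O[Ce](Cl)Cl)[C@H](OCc1ccc(OC)cc1)[C@@]24C | intermediate
20 | 2-bromopropanoate of the C34 tertiary alcohol (epimers at CHBr) | CC(C)(C)[Si](c1ccccc1)(c1ccccc1)OC[C@@]12[C@](OC)(OC4)C(C)=C[C@@H]1[C@](C)(OC(=O)C(C)Br)[C@H](OCc1ccc(OC)cc1)[C@@]24C | intermediate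
21 | C27 secondary alcohol | CC(C)(C)[Si](c1ccccc1)(c1ccccc1)OC[C@@]12[C@](OC)(OC4)C(C)=C[C@@H]1[C@](C)(OC(=O)C(C)Br)[C@H](O)[C@@]24C | intermediate
22 | C27 ketone | CC(C)(C)[Si](c1ccccc1)(c1ccccc1)OC[C@@]12[C@](OC)(OC4)C(C)=C[C@@H]1[C@](C)(OC(=O)C(C)Br)C(=O)[C@@]24C | intermediate
23 | β-hydroxy-γ-lactone, C29 epimer (C30 cis to O28) | CC(C)(C)[Si](c1ccccc1)(c1ccccc1)OC[C@@]12[C@](OC)(OC4)C(C)=C[C@@H]1[C@]5(C)OC(=O)[C@@H](C)[C@]5(O)[C@@]24C | intermediate
24 | β-hydroxy-γ-lactone with the C29 configuration of the target | CC(C)(C)[Si](c1ccccc1)(c1ccccc1)OC[C@@]12[C@](OC)(OC4)C(C)=C[C@@H]1[C@]5(C)OC(=O)[C@H](C)[C@]5(O)[C@@]24C | intermediate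
25 | C27 triethylsilyl ether | CC(C)(C)[Si](c1ccccc1)(c1ccccc1)OC[C@@]12[C@](OC)(OC4)C(C)=C[C@@H]1[C@]5(C)OC(=O)[C@H](C)[C@]5(O[Si](CC)(CC)CC)[C@@]24C | intermediate
26 | ring A enone with the C23 primary alcohol | CC(C)(C)[Si](c1ccccc1)(c1ccccc1)OC[C@@]12C(=O)C(C)=C[C@@H]1[C@]5(C)OC(=O)[C@H](C)[C@]5(O[Si](CC)(CC)CC)[C@]2(C)CO | intermediate
27 | C23 aldehyde | CC(C)(C)[Si](c1ccccc1)(c1ccccc1)OC[C@@]12C(=O)C(C)=C[C@@H]1[C@]5(C)OC(=O)[C@H](C)[C@]5(O[Si](CC)(CC)CC)[C@]2(C)C=O | intermediate
28 | C11,C14-epoxy ketone | CC(C)(C)[Si](c1ccccc1)(c1ccccc1)OC[C@@]12C(=O)[C@@]3(C)O[C@H]3[C@@H]1[C@]5(C)OC(=O)[C@H](C)[C@]5(O[Si](CC)(CC)CC)[C@]2(C)C=O | intermediate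
29 | sorbic acid, (2E,4E)-hexa-2,4-dienoic acid | C/C=C/C=C/C(=O)O | starting material
30 | (3E,5E)-hepta-3,5-dien-2-one | CC(=O)/C=C/C=C/C | intermediate
31 | aldol adduct (C23 carbinol, both epimers) | CC(C)(C)[Si](c1ccccc1)(c1ccccc1)OC[C@@]12C(=O)[C@@]3(C)O[C@H]3[C@@H]1[C@]5(C)OC(=O)[C@H](C)[C@]5(O[Si](CC)(CC)CC)[C@]2(C)C(O)CC(=O)/C=C/C=C/C | intermediate
32 | β-diketone with the epoxy ketone | CC(C)(C)[Si](c1ccccc1)(c1ccccc1)OC[C@@]12C(=O)[C@@]3(C)O[C@H]3[C@@H]1[C@]5(C)OC(=O)[C@H](C)[C@]5(O[Si](CC)(CC)CC)[C@]2(C)C(=O)CC(=O)/C=C/C=C/C | intermediate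
33 | tetracycle with ring B closed, O28–TES, C6–OTBDPS | CC(C)(C)[Si](c1ccccc1)(c1ccccc1)OC[C@]12C(=O)[C@@](C)(O)[C@@H]3\C(=C(O)/C=C/C=C/C)C(=O)[C@@]1(C)[C@@]1(O[Si](CC)(CC)CC)[C@@H](C)C(=O)O[C@@]1(C)[C@@H]32 | intermediate
34 | triol (C6–OH, C11–OH, C27–OH) | OC[C@]12C(=O)[C@@](C)(O)[C@@H]3\C(=C(O)/C=C/C=C/C)C(=O)[C@@]1(C)[C@@]1(O)[C@@H](C)C(=O)O[C@@]1(C)[C@@H]32 | intermediate
35 | C6 aldehyde | O=C[C@]12C(=O)[C@@](C)(O)[C@@H]3\C(=C(O)/C=C/C=C/C)C(=O)[C@@]1(C)[C@@]1(O)[C@@H](C)C(=O)O[C@@]1(C)[C@@H]32 | intermediate
36 | (E)-but-2-enal | C/C=C/C=O | starting material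
37 | (1E,3E)-1-iodopenta-1,3-diene | C/C=C/C=C/I | intermediate
38 | C6 dienyl carbinol (both C6 epimers) | C/C=C/C=C/C(O)[C@]12C(=O)[C@@](C)(O)[C@@H]3\C(=C(O)/C=C/C=C/C)C(=O)[C@@]1(C)[C@@]1(O)[C@@H](C)C(=O)O[C@@]1(C)[C@@H]32 | intermediate
39 | CNP0231466.1 | C/C=C/C=C/C(=O)[C@]12C(=O)[C@@](C)(O)[C@@H]3\C(=C(O)/C=C/C=C/C)C(=O)[C@@]1(C)[C@@]1(O)[C@@H](C)C(=O)O[C@@]1(C)[C@@H]32 | target

## Step count and least certain steps

Total: 32 steps. Longest linear sequence: 27 steps (steps 1 to 6, 10 to 23, 25 to 29, 31 and 32). Steps 7 to 9, 24 and 30 prepare the alkenol and the two sorbyl building blocks.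

**Step 12 (key step).** Three things may go wrong:

- a singlet 1,3-acyl shift, if sensitisation is incomplete;
- α-cleavage of the excited ketone towards the oxygen-bearing carbons C9 or C34;
- secondary photolysis of the donor–acceptor cyclopropane on prolonged irradiation.

Each of these lowers conversion to the 1,2-shift product. The fallback removes the ketone chromophore and uses the all-carbon di-π-methane version of the same skeletal change. It sets out from 14 and comes back at 18.

- The ketone of 14 is methylenated with Cp2TiMe2 (tetravalent titanium) in toluene at 70 °C to the 1,4-diene, the C11 methylidene compound F1.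
- Acetone-sensitised irradiation of F1 moves the exocyclic vinyl group from C34 to C14 and closes C34–C36, because this pathway keeps the secondary radical at C36 and not a primary one. The product is the isopropenyl cyclopropane F2.
- Protonation of F2 at the methylidene carbon with catalytic camphorsulfonic acid in dry CH2Cl2 gives the same silyloxy-assisted cyclopropylcarbinyl cation as in step 14, and this opens to 18.

The same compound F2 can also be reached from 15 by methylenation if the sulfonylation in step 14 should fail.

**Step 10.** The acetic acid released by the oxidant may destroy the acid-labile enol ether of 11 before it is captured. The alkenol may add para to the phenol oxygen instead of at C9. The dienone may dimerise if the intramolecular cycloaddition is slow. The fallback uses an aryl enol ether, which does not ionise under these conditions. It sets out from 7 and comes back at 13.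

- Prop-2-yn-1-ol is converted by copper-catalysed addition of MeMgBr and iodination into (Z)-3-iodo-2-methylprop-2-en-1-ol F3.
- Copper-catalysed coupling of F3 with 4-methoxyphenol (CuI, a phenanthroline ligand, Cs2CO3) gives, with retention of geometry, (Z)-3-(4-methoxyphenoxy)-2-methylprop-2-en-1-ol F4.
- Oxidation of 7 with PhI(OAc)2 in the presence of F4 and heating gives the racemic aryl ether adduct F5.
- (NH4)2Ce(NO3)6 (tetravalent cerium) in buffered aqueous MeCN removes the 4-methoxyphenyl group to give the racemic C27 alcohol F6.
- F6 is benzylated with NaH and 4-methoxybenzyl bromide to give 13.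

**Step 19 (with step 18).** Protonation of the lactone enolate may occur from the concave face or be unselective, so that the C30 methyl stays cis to O28. The fallback delivers the hydrogen by hydrogenation instead. It sets out from 23 and comes back at 24.

- The dianion of 23 (LiN(iPr)2, –78 °C) is trapped with PhSeBr to give the α-phenylselanyl lactone F7.
- Oxidation with H2O2 and syn-elimination, which can only go towards the methyl group because C27 carries no hydrogen, gives the α-methylidene lactone F8.
- Hydrogenation of F8 with RhCl(PPh3)3 (monovalent rhodium) adds hydrogen to the exposed convex face, the face of O28, and leaves the trisubstituted ring alkene untouched. The product is 24.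

**Step 27.** The diketonate may alkylate on oxygen, may fail to reach the hindered secondary epoxide carbon, or the epoxy ketone may rearrange under base. The fallback closes ring B by conjugate addition and hydroxylates afterwards, before the second carbonyl of the diketone is present. It sets out from 27 and comes back at 33.

- MeMgBr at –78 °C adds to the aldehyde of 27 to give the C23 methyl carbinol F9.
- Dess–Martin oxidation gives the methyl ketone F10.
- Me3SiOTf and Et3N, followed by catalytic Me3SiOTf, give the silyl enol ether of the methyl ketone, which adds to C14 of the enone (intramolecular Mukaiyama–Michael reaction). This closes ring B and leaves the C9 trimethylsilyl enol ether F11.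
- Dimethyldioxirane oxidises F11 from the open face (Rubottom oxidation) to the C11 tertiary α-hydroxy ketone F12.
- Soft enolisation of the ring B ketone of F12 with MgBr2·OEt2 and iPr2NEt and C-acylation at C15 with (2E,4E)-hexa-2,4-dienoyl chloride gives 33.

## Further compounds

F1 | step 12 | C11 methylidene analogue of 14 (1,4-diene) | CC(C)(C)[Si](c1ccccc1)(c1ccccc1)OC[C@@]12[C@](OC)(OC3)C(=C)[C@@](O[Si](C(C)C)(C(C)C)C(C)C)(C=C1)[C@H](OCc1ccc(OC)cc1)[C@@]23C
F2 | step 12 | isopropenyl cyclopropane (C11 methylidene analogue of 15) | CC(C)(C)[Si](c1ccccc1)(c1ccccc1)OC[C@@]12[C@](OC)(OC4)C(=C)[C@H]3[C@@H]1[C@@]3(O[Si](C(C)C)(C(C)C)C(C)C)[C@H](OCc1ccc(OC)cc1)[C@@]24C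
F3 | step 10 | (Z)-3-iodo-2-methylprop-2-en-1-ol | OC/C(C)=C\I
F4 | step 10 | (Z)-3-(4-methoxyphenoxy)-2-methylprop-2-en-1-ol | OC/C(C)=C\Oc1ccc(OC)cc1
F5 | step 10 | racemic adduct with a 4-methoxyphenyl ether on O28 | CC(C)(C)[Si](c1ccccc1)(c1ccccc1)OC[C@@]12[C@](OC)(OC3)C(=O)[C@@](O[Si](C(C)C)(C(C)C)C(C)C)(C=C1)[C@H](Oc1ccc(OC)cc1)[C@@]23C.CC(C)(C)[Si](c1ccccc1)(c1ccccc1)OC[C@]12[C@@](OC)(OC3)C(=O)[C@](O[Si](C(C)C)(C(C)C)C(C)C)(C=C1)[C@@H](Oc1ccc(OC)cc1)[C@]23C
F6 | step 10 | racemic adduct with free C27 hydroxyl | CC(C)(C)[Si](c1ccccc1)(c1ccccc1)OC[C@@]12[C@](OC)(OC3)C(=O)[C@@](O[Si](C(C)C)(C(C)C)C(C)C)(C=C1)[C@H](O)[C@@]23C.CC(C)(C)[Si](c1ccccc1)(c1ccccc1)OC[C@]12[C@@](OC)(OC3)C(=O)[C@](O[Si](C(C)C)(C(C)C)C(C)C)(C=C1)[C@@H](O)[C@]23C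
F7 | step 19 | α-phenylselanyl lactone (C29 epimers) | CC(C)(C)[Si](c1ccccc1)(c1ccccc1)OC[C@@]12[C@](OC)(OC4)C(C)=C[C@@H]1[C@]5(C)OC(=O)C(C)([Se]c6ccccc6)[C@]5(O)[C@@]24C
F8 | step 19 | α-methylidene β-hydroxy γ-lactone | CC(C)(C)[Si](c1ccccc1)(c1ccccc1)OC[C@@]12[C@](OC)(OC4)C(C)=C[C@@H]1[C@]5(C)OC(=O)C(=C)[C@]5(O)[C@@]24C
F9 | step 27 | C23 methyl carbinol (both epimers) with the ring A enone | CC(C)(C)[Si](c1ccccc1)(c1ccccc1)OC[C@@]12C(=O)C(C)=C[C@@H]1[C@]5(C)OC(=O)[C@H](C)[C@]5(O[Si](CC)(CC)CC)[C@]2(C)C(C)O
F10 | step 27 | C23 methyl ketone with the ring A enone | CC(C)(C)[Si](c1ccccc1)(c1ccccc1)OC[C@@]12C(=O)C(C)=C[C@@H]1[C@]5(C)OC(=O)[C@H](C)[C@]5(O[Si](CC)(CC)CC)[C@]2(C)C(C)=O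
F11 | step 27 | ring B closed, C9 trimethylsilyl enol ether | CC(C)(C)[Si](c1ccccc1)(c1ccccc1)OC[C@]12C(O[Si](C)(C)C)=C(C)[C@@H]3CC(=O)[C@@]1(C)[C@@]1(O[Si](CC)(CC)CC)[C@@H](C)C(=O)O[C@@]1(C)[C@@H]32
F12 | step 27 | ring B closed, C11 tertiary α-hydroxy ketone, C15 methylene | CC(C)(C)[Si](c1ccccc1)(c1ccccc1)OC[C@]12C(=O)[C@@](C)(O)[C@@H]3CC(=O)[C@@]1(C)[C@@]1(O[Si](CC)(CC)CC)[C@@H](C)C(=O)O[C@@]1(C)[C@@H]32
A1 | alternative 1 | 3-(benzyloxy)-2-oxopropanal | O=CC(=O)COCc1ccccc1
A2 | alternative 1 | dimethyl 3-oxopentanedioate | COC(=O)CC(=O)CC(=O)OC
A3 | alternative 1 | bis-enol diquinane tetramethyl ester with benzyloxymethyl on C8 | COC(=O)C1=C(O)[C@H](C(=O)OC)[C@@H]2C(C(=O)OC)=C(O)[C@H](C(=O)OC)[C@]12COCc1ccccc1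
A4 | alternative 2 | ring A seco aldehyde (C9 aldehyde on C8, acetyl C11 on C14, O28 trimethylsilyl ether) | O=C[C@@]1(C(=O)/C=C/C=C/C)[C@@]2(C)C(=O)/C(=C(O)/C=C/C=C/C)[C@@H](C(C)=O)[C@@H]1[C@]3(C)OC(=O)[C@H](C)[C@]23O[Si](C)(C)C
A5 | alternative 2 | 3-benzyl-5-(2-hydroxyethyl)-4-methylthiazolium chloride | Cc1c(CCO)sc[n+]1Cc1ccccc1.[Cl-]
A6 | alternative 2 | O28 trimethylsilyl ether of the target | C/C=C/C=C/C(=O)[C@]12C(=O)[C@@](C)(O)[C@@H]3\C(=C(O)/C=C/C=C/C)C(=O)[C@@]1(C)[C@@]1(O[Si](C)(C)C)[C@@H](C)C(=O)O[C@@]1(C)[C@@H]32
A7 | alternative 3 | hydroazulene tetraketone (C8 and C25 not yet joined, both epimerisable) | C/C=C/C=C/C(=O)C1C(=O)[C@@](C)(O[Si](CC)(CC)CC)[C@@H]2CC(=O)C(C)C(=O)[C@@](C)(O[Si](C)(C)C)[C@@H]21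
A8 | alternative 3 | [Fe(DMF)3Cl2][FeCl4] | CN(C)C=O.CN(C)C=O.CN(C)C=O.[Fe+3].[Fe+3].[Cl-].[Cl-].[Cl-].[Cl-].[Cl-].[Cl-]
A9 | alternative 3 | tricyclic tetraketone with rings A, B and C | C/C=C/C=C/C(=O)[C@]12C(=O)[C@@](C)(O[Si](CC)(CC)CC)[C@@H]3CC(=O)[C@@]1(C)C(=O)[C@@](C)(O[Si](C)(C)C)[C@@H]32
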